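**Retrosynthetic overview**

- Target: (3S)-5,7-dihydroxy-3-(5-hydroxy-2,2-dimethyl-2H-chromen-8-yl)chroman-4-one. Ring A is the 5,7-dioxygenated benzo ring, ring C the pyranone, ring B the aryl group on C3, ring D the dimethylpyran fused to ring B through O2' and C3'.
- Feature used: in ring C the C4–C4a bond and the O1–C2 bond both trace back to one aryl ester, because ring A is a 3,5-dioxygenated phenol whose two carbons ortho to the ester oxygen are equivalent. Ring C is therefore cut back to a 3,5-bis(MOM-oxy)phenyl 2-arylacrylate.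
- Ring C first: light moves the acryloyl group from oxygen to the ortho carbon (C4–C4a) and the freed phenol adds 6-endo to the CH2 terminus (O1–C2), giving the racemic isoflavanone. The ester comes from 2,4-dihydroxyacetophenone (as its enol triflate), CO and bis-MOM phloroglucinol.
- Ring D second, after the light step: O2'-debenzylation, 1,1-dimethylpropargyl ether, Claisen rearrangement to C3' and electrocyclisation.
- C3 last: transfer-hydrogenative dynamic kinetic resolution to the cis (3S,4S) alcohol, reoxidation of C4, removal of the three MOM groups.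

Key step: step 6

Remark: C3 of the target is S; C4 outranks C2 at C3 in both the ketone and the C4 alcohol, so the cis alcohol required from the reduction is (3S,4S). 3-Chloro-3-methylbut-1-yne is taken as a purchased reagent.

**Route**

Step 1
Reactants: 1 2,4-dihydroxyacetophenone
Product: 2 1-[2-hydroxy-4-(methoxymethoxy)phenyl]ethanone
Conditions: MOMCl (1.1 equiv), K2CO3, acetone, 0 °C → rt
Reagents that add atoms: chloromethyl methyl ether (MOMCl), COCCl
Why: Williamson-type O-alkylation; the C2 hydroxyl is held in a hydrogen bond to the acetyl oxygen, so only the C4 phenoxide should be alkylated.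

Step 2
Reactants: 2 1-[2-hydroxy-4-(methoxymethoxy)phenyl]ethanone
Product: 3 1-[2-(benzyloxy)-4-(methoxymethoxy)phenyl]ethanone
Conditions: BnBr, K2CO3, Bu4NI (cat.), DMF, 60 °C
Reagents that add atoms: benzyl bromide, BrCc1ccccc1
Why: Williamson etherification; the chelated C2 phenol should be alkylated on warming in DMF, and the MOM acetal is stable to base.

Step 3
Reactants: 3 1-[2-(benzyloxy)-4-(methoxymethoxy)phenyl]ethanone
Product: 4 1-[2-(benzyloxy)-4-(methoxymethoxy)phenyl]vinyl trifluoromethanesulfonate
Conditions: KN(SiMe3)2 (1.1 equiv), THF, −78 °C; then PhNTf2, −78 → 0 °C; quick filtration through Et3N-treated silica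
Reagents that add atoms: N-phenylbis(trifluoromethanesulfonimide) (PhNTf2), O=S(=O)(N(c1ccccc1)S(=O)(=O)C(F)(F)F)C(F)(F)F
Why: Enolate O-triflation; the methyl ketone has one enolisable position and its potassium enolate should be sulfonylated on oxygen to the 1-arylvinyl triflate.

Step 4
Reactants: 5 phloroglucinol
Product: 6 3,5-bis(methoxymethoxy)phenol
Conditions: MOMCl (2.0 equiv), K2CO3, acetone, 0 °C → rt; chromatography
Reagents that add atoms: chloromethyl methyl ether (MOMCl), COCCl
Why: Statistical Williamson-type O-alkylation of a symmetric triphenol; the bis-ether is separated from the mono- and tris-ethers, which can be recycled.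

Step 5
Reactants: 4 1-[2-(benzyloxy)-4-(methoxymethoxy)phenyl]vinyl trifluoromethanesulfonate; 6 3,5-bis(methoxymethoxy)phenol
Product: 7 3,5-bis(methoxymethoxy)phenyl 2-[2-(benzyloxy)-4-(methoxymethoxy)phenyl]acrylate
Conditions: Pd(OAc)2 (5 mol%), Xantphos (6 mol%), CO (1 atm), Et3N, toluene, 60 °C
Reagents that add atoms: carbon monoxide, [C-]#[O+]
Why: Palladium-catalysed carbonylative esterification (aryloxycarbonylation) of an enol triflate; oxidative addition of zerovalent palladium, CO insertion and capture of the acylpalladium by the phenoxide of 6 should give the aryl acrylate with the alkene untouched.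

Step 6
Reactants: 7 3,5-bis(methoxymethoxy)phenyl 2-[2-(benzyloxy)-4-(methoxymethoxy)phenyl]acrylate
Product: 9 (±)-3-[2-(benzyloxy)-4-(methoxymethoxy)phenyl]-5,7-bis(methoxymethoxy)chroman-4-one, via hydroxyaryl vinyl ketone 8 (not isolated)
Conditions: hν (254 nm, low-pressure Hg lamp, quartz), degassed MeCN (5 mM), 20 °C; lamp off, then Et3N (0.5 equiv), rt
Reagents that add atoms: none
Why: Excitation of the aryl ester should cleave the ArO–C(=O) bond to a solvent-caged phenoxyl/2-arylacryloyl radical pair that recombines at a ring A carbon ortho to oxygen (C4–C4a) and tautomerises to the hydrogen-bonded hydroxyaryl vinyl ketone 8. The closest known reaction type is the photo-Fries rearrangement of aryl esters of α,β-unsaturated acids (3-methylbut-2-enoates, cinnamates) followed by base-induced closure to chroman-4-ones and flavanones, and the 2-arylacrylate is a further member of that ester class. Ring C then closes by 6-endo-trig oxa-Michael addition of the phenol oxygen to the unsubstituted CH2 terminus (O1–C2), the closure that α-methylene deoxybenzoins undergo in the classical formaldehyde route to isoflavanones. C3 becomes stereogenic on protonation of the enolate and is formed racemic, since nothing in substrate or medium is chiral; it is set in step 10. The step needs ortho rather than para recombination and ring closure rather than alkene oligomerisation: the two ortho carbons are equivalent by the symmetry of ring A, the para carbon is flanked by two MOM-oxy groups, a para isomer cannot cyclise and stays a base-extractable phenol, and high dilution disfavours bimolecular alkene reactions. The 1,1-disubstituted alkene has no E/Z channel to waste light, the unsaturated acyl radical loses CO only slowly, and base is added after the lamp is off so that the light-stable chelated ketone 8, not the chromanone, sits in the beam.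

Step 7
Reactants: 9 (±)-3-[2-(benzyloxy)-4-(methoxymethoxy)phenyl]-5,7-bis(methoxymethoxy)chroman-4-one
Product: 10 (±)-3-[2-hydroxy-4-(methoxymethoxy)phenyl]-5,7-bis(methoxymethoxy)chroman-4-one
Conditions: H2 (1 atm), 10% Pd/C, EtOAc, rt
Reagents that add atoms: none
Why: Catalytic hydrogenolysis of the benzyl aryl ether; the MOM acetals and the hindered, donor-conjugated aryl ketone should be inert under these conditions.

Step 8
Reactants: 10 (±)-3-[2-hydroxy-4-(methoxymethoxy)phenyl]-5,7-bis(methoxymethoxy)chroman-4-one; 11 3-chloro-3-methylbut-1-yne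
Product: 12 (±)-5,7-bis(methoxymethoxy)-3-[4-(methoxymethoxy)-2-(2-methylbut-3-yn-2-yloxy)phenyl]chroman-4-one
Conditions: DBU, CuCl2·2H2O (1 mol%), MeCN, 0 °C → rt, Ar
Reagents that add atoms: none
Why: Copper-catalysed O-propargylation of a phenol with a tertiary propargylic chloride; the 2'-OH is the only free phenol, the other three being MOM ethers.

Step 9
Reactants: 12 (±)-5,7-bis(methoxymethoxy)-3-[4-(methoxymethoxy)-2-(2-methylbut-3-yn-2-yloxy)phenyl]chroman-4-one
Product: 14 (±)-5,7-bis(methoxymethoxy)-3-[5-(methoxymethoxy)-2,2-dimethyl-2H-chromen-8-yl]chroman-4-one, via allenylphenol 13 (not isolated)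
Conditions: xylene, 140 °C, Ar
Reagents that add atoms: none
Why: Aromatic propargyl Claisen rearrangement to C3' (the only free ortho carbon), then 1,5-hydrogen shift of allenylphenol 13 and oxa-6π electrocyclisation should close ring D as the 2,2-dimethyl-2H-chromene with its oxygen on C2'.

Step 10
Reactants: 14 (±)-5,7-bis(methoxymethoxy)-3-[5-(methoxymethoxy)-2,2-dimethyl-2H-chromen-8-yl]chroman-4-one
Product: 15 (3S,4S)-5,7-bis(methoxymethoxy)-3-[5-(methoxymethoxy)-2,2-dimethyl-2H-chromen-8-yl]chroman-4-ol
Conditions: RuCl[(S,S)-TsDPEN](p-cymene) (5 mol%), HCO2H/Et3N (5:2), EtOAc, 40 °C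
Reagents that add atoms: none
Why: Noyori-type asymmetric transfer hydrogenation with dynamic kinetic resolution; Et3N should epimerise C3 through the enol faster than the ketone is reduced, the (S,S) catalyst should deliver hydride to the C4 face that gives 4S (the sense it shows with aryl alkyl ketones and chroman-4-one) and only to the enantiomer whose C3 aryl group lies on the opposite face, so the cis (3S,4S) alcohol is expected, while the chromene alkene is not a substrate for this catalyst.

Step 11
Reactants: 15 (3S,4S)-5,7-bis(methoxymethoxy)-3-[5-(methoxymethoxy)-2,2-dimethyl-2H-chromen-8-yl]chroman-4-ol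
Product: 16 (3S)-5,7-bis(methoxymethoxy)-3-[5-(methoxymethoxy)-2,2-dimethyl-2H-chromen-8-yl]chroman-4-one
Conditions: Dess–Martin periodinane (1.3 equiv), NaHCO3, CH2Cl2, 0 °C → rt
Reagents that add atoms: none
Why: Dess–Martin oxidation of the benzylic alcohol under bicarbonate buffer should return the C4 ketone without acid or base strong enough to enolise C3, so the (3S) centre is kept.

Step 12
Reactants: 16 (3S)-5,7-bis(methoxymethoxy)-3-[5-(methoxymethoxy)-2,2-dimethyl-2H-chromen-8-yl]chroman-4-one
Product: 17 (3S)-5,7-dihydroxy-3-(5-hydroxy-2,2-dimethyl-2H-chromen-8-yl)chroman-4-one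
Conditions: ZnBr2 (3 equiv), n-PrSH (6 equiv), CH2Cl2, 0 °C, 10–15 min; aq. NaHCO3
Reagents that add atoms: none
Why: Lewis acid-assisted acetal exchange; ZnBr2 activates each MOM acetal and the thiol takes up the methoxymethyl group within minutes at 0 °C, a brief non-protic treatment chosen to spare the enolisable C3 centre and the chromene.

**Compound list**

1 | 2,4-dihydroxyacetophenone | CC(=O)c1ccc(O)cc1O | starting material
2 | 1-[2-hydroxy-4-(methoxymethoxy)phenyl]ethanone | CC(=O)c1ccc(OCOC)cc1O | intermediate
3 | 1-[2-(benzyloxy)-4-(methoxymethoxy)phenyl]ethanone | CC(=O)c1ccc(OCOC)cc1OCc1ccccc1 | intermediate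
4 | 1-[2-(benzyloxy)-4-(methoxymethoxy)phenyl]vinyl trifluoromethanesulfonate | C=C(OS(=O)(=O)C(F)(F)F)c1ccc(OCOC)cc1OCc1ccccc1 | intermediate
5 | phloroglucinol (benzene-1,3,5-triol) | Oc1cc(O)cc(O)c1 | starting material
6 | 3,5-bis(methoxymethoxy)phenol | Oc1cc(OCOC)cc(OCOC)c1 | intermediate
7 | 3,5-bis(methoxymethoxy)phenyl 2-[2-(benzyloxy)-4-(methoxymethoxy)phenyl]acrylate (key-step precursor) | C=C(C(=O)Oc1cc(OCOC)cc(OCOC)c1)c1ccc(OCOC)cc1OCc1ccccc1 | intermediate
8 | 2-[2-(benzyloxy)-4-(methoxymethoxy)phenyl]-1-[2-hydroxy-4,6-bis(methoxymethoxy)phenyl]prop-2-en-1-one (formed and consumed in step 6) | C=C(C(=O)c1c(O)cc(OCOC)cc1OCOC)c1ccc(OCOC)cc1OCc1ccccc1 | intermediate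
9 | (±)-3-[2-(benzyloxy)-4-(methoxymethoxy)phenyl]-5,7-bis(methoxymethoxy)chroman-4-one (racemic 2'-benzyloxy-4',5,7-tris(methoxymethoxy)isoflavanone, key-step product) | O=C1C(c2ccc(OCOC)cc2OCc2ccccc2)COc2cc(OCOC)cc(OCOC)c21 | intermediate
10 | (±)-3-[2-hydroxy-4-(methoxymethoxy)phenyl]-5,7-bis(methoxymethoxy)chroman-4-one | O=C1C(c2ccc(OCOC)cc2O)COc2cc(OCOC)cc(OCOC)c21 | intermediate
11 | 3-chloro-3-methylbut-1-yne | CC(C)(Cl)C#C | starting material
12 | (±)-5,7-bis(methoxymethoxy)-3-[4-(methoxymethoxy)-2-(2-methylbut-3-yn-2-yloxy)phenyl]chroman-4-one | O=C1C(c2ccc(OCOC)cc2OC(C)(C)C#C)COc2cc(OCOC)cc(OCOC)c21 | intermediate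
13 | (±)-3-[2-hydroxy-4-(methoxymethoxy)-3-(3-methylbuta-1,2-dien-1-yl)phenyl]-5,7-bis(methoxymethoxy)chroman-4-one (formed and consumed in step 9) | O=C1C(c2ccc(OCOC)c(C=C=C(C)C)c2O)COc2cc(OCOC)cc(OCOC)c21 | intermediate
14 | (±)-5,7-bis(methoxymethoxy)-3-[5-(methoxymethoxy)-2,2-dimethyl-2H-chromen-8-yl]chroman-4-one | O=C1C(c2ccc(OCOC)c3C=CC(C)(C)Oc23)COc2cc(OCOC)cc(OCOC)c21 | intermediate
15 | (3S,4S)-5,7-bis(methoxymethoxy)-3-[5-(methoxymethoxy)-2,2-dimethyl-2H-chromen-8-yl]chroman-4-ol (cis) | O[C@H]1[C@@H](c2ccc(OCOC)c3C=CC(C)(C)Oc23)COc2cc(OCOC)cc(OCOC)c21 | intermediate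
16 | (3S)-5,7-bis(methoxymethoxy)-3-[5-(methoxymethoxy)-2,2-dimethyl-2H-chromen-8-yl]chroman-4-one | O=C1[C@@H](c2ccc(OCOC)c3C=CC(C)(C)Oc23)COc2cc(OCOC)cc(OCOC)c21 | intermediate
17 | (3S)-5,7-dihydroxy-3-(5-hydroxy-2,2-dimethyl-2H-chromen-8-yl)chroman-4-one | CC1(C)C=Cc2c(O)ccc([C@H]3COc4cc(O)cc(O)c4C3=O)c2O1 | target

**Step count**

Total: 12 steps. Longest linear sequence: 11 steps (1 → 17 through steps 1–3 and 5–12); step 4 is a one-step side branch from 5.

**Steps most likely to fail**

1. Step 6. The radical pair may recombine at the para carbon or escape the cage (returning phenol 6). The acrylate may oligomerise, the benzyl aryl ether may be cleaved by the same light, and the strongly absorbing product may slow conversion. If ring closure begins before the lamp is off, the chromanone may undergo secondary photochemistry.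
Fallback: a polar acylation replaces the light step. It sets out from phloroglucinol 5 and vinyl triflate 4 and comes back at hydroxy ketone 8, hence at 9. Phloroglucinol 5 is fully etherified (MOMCl, K2CO3, acetone, reflux) to 1,3,5-tris(methoxymethoxy)benzene F1. Triflate 4 is aminocarbonylated (Pd(OAc)2, Xantphos, CO, MeNH(OMe)·HCl, Et3N, toluene, 60 °C) to the Weinreb amide 2-[2-(benzyloxy)-4-(methoxymethoxy)phenyl]-N-methoxy-N-methylacrylamide F2. F1 is lithiated between two acetal oxygens (n-BuLi, THF, 0 °C) and the aryllithium is added to F2 at −78 °C with an inverse acidic quench, which should give 2-[2-(benzyloxy)-4-(methoxymethoxy)phenyl]-1-[2,4,6-tris(methoxymethoxy)phenyl]prop-2-en-1-one F3. Brief treatment with dilute HCl in MeOH/THF at 0 °C should cleave one of the two equivalent MOM ethers next to the carbonyl to give 8, which is closed with Et3N to 9 as in step 6.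

2. Step 10. Hydride transfer to the doubly donor-conjugated, peri-substituted C4 carbonyl may be too slow, or reduction may outrun C3 epimerisation so that diastereo- and enantioselectivity fall. Base may also open ring C by retro-oxa-Michael reaction, and the facial sense on this hindered ketone remains to be confirmed.
Fallback: enantioselective protonation replaces reduction and reoxidation. It sets out from 14 and comes back at 16, so that 15 and step 11 fall away. Ketone 14 is trapped (TMSCl present, LiN(SiMe3)2, THF, −78 °C) as the silyl enol ether 5,7-bis(methoxymethoxy)-3-[5-(methoxymethoxy)-2,2-dimethyl-2H-chromen-8-yl]-4-(trimethylsilyloxy)-2H-chromene F4. F4 is protonated at C3 with phenol as stoichiometric proton source under a BINOL-derived chiral N-triflyl thiophosphoramide catalyst (toluene, rt), the catalyst enantiomer being chosen to deliver (3S)-16. The reaction type relied on is catalytic enantioselective protonation of silyl enol ethers of 2-aryl cyclic ketones.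

3. Step 12. Enolisation of C3 during acetal cleavage would erode the enantiomeric purity set in step 10. The Lewis acid/thiol pair may also add to or open the chromene, and the least activated MOM ethers may be cleaved incompletely.
Fallback: the protecting groups are exchanged while the material is still racemic, so that the last unmasking uses fluoride. It sets out from 14 and comes back at 17. The MOM groups of 14 are removed (HCl, MeOH, 45 °C) to give (±)-5,7-dihydroxy-3-(5-hydroxy-2,2-dimethyl-2H-chromen-8-yl)chroman-4-one F5. F5 is silylated (TBSCl, imidazole, DMAP, DMF, 40 °C) to (±)-5,7-bis(tert-butyldimethylsilyloxy)-3-[5-(tert-butyldimethylsilyloxy)-2,2-dimethyl-2H-chromen-8-yl]chroman-4-one F6. F6 is reduced as in step 10 to (3S,4S)-5,7-bis(tert-butyldimethylsilyloxy)-3-[5-(tert-butyldimethylsilyloxy)-2,2-dimethyl-2H-chromen-8-yl]chroman-4-ol F7 and oxidised as in step 11 to (3S)-5,7-bis(tert-butyldimethylsilyloxy)-3-[5-(tert-butyldimethylsilyloxy)-2,2-dimethyl-2H-chromen-8-yl]chroman-4-one F8. HF·pyridine in THF/pyridine at 0 °C should then free 17 under buffered, non-enolising conditions.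

**Further compounds**

F1 | step 6 | 1,3,5-tris(methoxymethoxy)benzene | COCOc1cc(OCOC)cc(OCOC)c1
F2 | step 6 | 2-[2-(benzyloxy)-4-(methoxymethoxy)phenyl]-N-methoxy-N-methylacrylamide | C=C(C(=O)N(C)OC)c1ccc(OCOC)cc1OCc1ccccc1
F3 | step 6 | 2-[2-(benzyloxy)-4-(methoxymethoxy)phenyl]-1-[2,4,6-tris(methoxymethoxy)phenyl]prop-2-en-1-one | C=C(C(=O)c1c(OCOC)cc(OCOC)cc1OCOC)c1ccc(OCOC)cc1OCc1ccccc1
F4 | step 10 | 5,7-bis(methoxymethoxy)-3-[5-(methoxymethoxy)-2,2-dimethyl-2H-chromen-8-yl]-4-(trimethylsilyloxy)-2H-chromene | C[Si](C)(C)OC1=C(c2ccc(OCOC)c3C=CC(C)(C)Oc23)COc2cc(OCOC)cc(OCOC)c21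
F5 | step 12 | (±)-5,7-dihydroxy-3-(5-hydroxy-2,2-dimethyl-2H-chromen-8-yl)chroman-4-one | CC1(C)C=Cc2c(O)ccc(C3COc4cc(O)cc(O)c4C3=O)c2O1
F6 | step 12 | (±)-5,7-bis(tert-butyldimethylsilyloxy)-3-[5-(tert-butyldimethylsilyloxy)-2,2-dimethyl-2H-chromen-8-yl]chroman-4-one | O=C1C(c2ccc(O[Si](C)(C)C(C)(C)C)c3C=CC(C)(C)Oc23)COc2cc(O[Si](C)(C)C(C)(C)C)cc(O[Si](C)(C)C(C)(C)C)c21
F7 | step 12 | (3S,4S)-5,7-bis(tert-butyldimethylsilyloxy)-3-[5-(tert-butyldimethylsilyloxy)-2,2-dimethyl-2H-chromen-8-yl]chroman-4-ol | O[C@H]1[C@@H](c2ccc(O[Si](C)(C)C(C)(C)C)c3C=CC(C)(C)Oc23)COc2cc(O[Si](C)(C)C(C)(C)C)cc(O[Si](C)(C)C(C)(C)C)c21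
F8 | step 12 | (3S)-5,7-bis(tert-butyldimethylsilyloxy)-3-[5-(tert-butyldimethylsilyloxy)-2,2-dimethyl-2H-chromen-8-yl]chroman-4-one | O=C1[C@@H](c2ccc(O[Si](C)(C)C(C)(C)C)c3C=CC(C)(C)Oc23)COc2cc(O[Si](C)(C)C(C)(C)C)cc(O[Si](C)(C)C(C)(C)C)c21
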